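The target is what each flask is asked to hold at the end, and it can form only as far as the partner reaches the starting material.

    starting material + partner → target (k1 = 1.5 M⁻¹ h⁻¹, Ea1 = 86.0 kJ mol⁻¹)
    second substrate + partner → second product (k2 = 1.9 M⁻¹ h⁻¹, Ea2 = 58.0 kJ mol⁻¹)
    third substrate + partner → third product (k3 = 0.036 M⁻¹ h⁻¹, Ea3 = 72.0 kJ mol⁻¹)
    second substrate → decomposition product (k4 = 1.2 × 10⁻⁴ h⁻¹, Ea4 = 128 kJ mol⁻¹)
    target ⇌ isomer of the product (K5 = 6.1, k5 = 0.16 h⁻¹, Ea5 = 110 kJ mol⁻¹, ΔH5 = −33.0 kJ mol⁻¹)
    partner → decomposed reagent (k6 = 0.13 h⁻¹, Ea6 = 108 kJ mol⁻¹)
    (constants at 50 °C)

| setting | amber | violet | grey |
|---|---|---|---|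
| starting material | 0.46 M | 0.46 M | 0.46 M |
| partner | 0.460 M | 0.460 M | 0.460 M |
| second substrate | 0.0920 M | 0.0920 M | 0.0920 M |
| third substrate | 0.920 M | 0.920 M | 0.920 M |
| temperature | 30 °C | 50 °C |  |
| time | 30 h | 30 h | 30 h |
| remark |  |  | at 50 °C until 20 h, from then on at 30 °C |

* the flask that comes out highest in amount of target, in percent of the starting material charged, or "all alike" when all lie within 1.5 percentage points (amber / violet / grey / all alike)
* target at the end, in percent of the starting material charged, amber
* target at the end, in percent of the starting material charged, violet
* target at the end, in percent of the starting material charged, grey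

- constants are those at 50 °C; use the activation energies and enthalpies for any other temperature

The partner is the limiting reagent: its 0.460 M faces 1.47 M of substrates, and it also decays. Every consumption of partner is first order in partner, so we define θ as the time integral of the partner concentration and call it the partner dose. Each substrate then falls as the exponential of minus its rate constant times θ, the decay has taken 0.13 h⁻¹ times θ, and the balance becomes algebraic in θ. We drop the decomposition of second substrate, since 0.00360 is its whole exponent.

At 50 °C we start from 40.0 M·min, one e-fold of starting material. At that dose the second substrate, third substrate and decay take 0.175 M, and the balance then returns 38.8 M·min. The pass swings about its solution, so we take the mean as the exhaustion dose, the θ at which the balance leaves zero partner: 39.4 M·min. It leaves 37.4 % of the starting material, so 62.6 % is converted.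

The partner's initial loss constant is 1.03 h⁻¹, a time of 58.4 min, which is shorter than 20 h, so violet and grey receive this dose while hot. Target relaxes to its isomer in 5.37 h, shorter than 30 h. Counting the product as made at the start, violet ends near 9.02 %.

Arrhenius factors between two fixed temperatures scale as powers of the activation energies, so cooling slows isomerisation by 14.9. With 13.7, the cold relaxation time is 3.62 d, longer than 30 h. For grey we reckon 10.1 % at the change and a slow fall towards 4.26 %, which puts its end near 9.48 %. For amber we did not reckon a cold dose: we borrow the hot conversion and age the product over the full time, which gives a rough 44.3 %, so in this reckoning amber comes out highest. We reforge the mean by running the pass once more from it, which returns 39.3 M·min against 39.4 M·min. This pass tests the dose and leaves untouched both the product counted as made at the start and amber's borrowed hot conversion.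

The forecast names amber, with 45.2 % for amber, 9.1 % for violet and 9.9 % for grey, a little above ours in violet and grey; it too works with θ, by which “the partner balance becomes algebraic”.

The flasks end at 45.2 % in amber, 9.09 % in violet and 9.90 % in grey, so amber is highest. Violet keeps 37 % of its starting material, against the 37.4 % that 39.4 M·min leaves. A neighbour of grey gets 0.12 M of partner. We start there from 420 M·s, and one pass returns 475 M·s. The mean dose 448 M·s is smaller than 39.4 M·min and leaves 83.0 % of the starting material; the neighbour holds 82.7 %. Grey's target share of its converted material then gives 2.69 %, and the neighbour ends with 2.70 % of target.

The constants stand for no real mixture; the result is computed.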